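Carotenoid numbering is used; primed locants belong to the ε end. Everything rests on the cyclohexene ring C1'–C6': its unfunctionalised C2'H2–C3'H2 bridge between the quaternary gem-dimethyl carbon C1' and the vinylic C4' is the retron of a [4+2] cycloaddition. A Lewis-acid-catalysed Diels–Alder reaction of 2,4-dimethylpenta-1,3-diene (C4'=C5'–C6'=C1') with acrolein, an ethylene equivalent, forges C1'–C2' and C3'–C4' in one operation. The formyl group is then excised and the C5'=C6' alkene is moved to C4'=C5' by a [2,3]-Wittig shift that relays a carbinol centre to C6'. Two Wittig couplings (C15 + C10 + C15) build the polyene; the 5,8-epoxide ring comes from an axially chiral α-hydroxyallene.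

Key step: step 1

Remark: 3-methylpenta-1,4-dien-3-ol and (2E,4E,6E)-2,7-dimethylocta-2,4,6-trienedial are taken as catalog compounds.
Remark: the C5 bromide, its ether and the rearranged carbinol are carried as E/Z mixtures at the central C=C bond of the C5 unit (the carbinol also as a mixture at its carbinol carbon); both elements are erased by the ionisation in step 8, so these SMILES carry no descriptor there.

Step 1
Reactants: 1 2,4-dimethylpenta-1,3-diene; 2 acrolein
Product: 3 rac-2,2,4-trimethylcyclohex-3-ene-1-carbaldehyde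
Conditions: Me2AlCl (0.2 equiv), CH2Cl2, −78 → −20 °C, diene in slight excess
Reagents that add atoms: none
Why: Lewis-acid-catalysed normal-demand Diels–Alder reaction, the closest known types being alkylaluminium- or BF3-catalysed additions of acrolein to alkylated butadienes and the ionic variant with allyl-cation dienophiles. Me2AlCl lowers the LUMO of acrolein and the cycloaddition is strongly asynchronous: the unhindered CH2 terminus of the diene (C4') bonds first to the acrolein β-carbon (C3'), positive charge spreads over the tertiary allyl unit C5'–C6'–C1', and the aluminium enolate α-carbon (C2') then closes onto the gem-dimethyl terminus C1'. The six-membered ring is closed in the [4+2] mode, suprafacially on both partners, so the quaternary carbon is made in the ring-closing event and not by an intermolecular attack on a hindered centre. The only new stereocentre (the formyl-bearing carbon) forms as a racemate and is deleted in step 2, so neither regio- nor endo/exo selectivity is needed: either orientation leads to the same hydrocarbon. The step does need chemoselectivity for the carbocyclic [4+2] mode over cationic oligomerisation of the diene, ene reaction and closure through oxygen to a dihydropyran. The 2-methyl group of the diene destabilises the s-trans rotamer and so offsets the penalty of the cis-methyl group at C1', while a substoichiometric, proton-scavenging alkylaluminium Lewis acid at low temperature suppresses proton-initiated polymerisation.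

Step 2
Reactants: 3 rac-2,2,4-trimethylcyclohex-3-ene-1-carbaldehyde
Product: 4 1,5,5-trimethylcyclohex-1-ene
Conditions: [RhCl(cod)]2 (2.5 mol%), dppp (5 mol%), diglyme, 160 °C, product distilled out
Reagents that add atoms: none
Why: Tsuji–Wilkinson-type catalytic decarbonylation (formyl C–H oxidative addition, CO de-insertion, C–H reductive elimination) removes the activating group and with it the only stereocentre, leaving the C2'H2–C3'H2 bridge unfunctionalised.

Step 3
Reactants: 4 1,5,5-trimethylcyclohex-1-ene
Product: 5 2,4,4-trimethylcyclohex-2-en-1-one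
Conditions: Rh2(cap)4 (cap = caprolactamate, 1 mol%), t-BuOOH (70% aq., 5 equiv), K2CO3 (0.5 equiv), CH2Cl2, rt
Reagents that add atoms: tert-butyl hydroperoxide CC(C)(C)OO
Why: Radical allylic oxidation (allylic hydrogen abstraction, peroxide transfer, Kornblum–DeLaMare collapse to the ketone): C4' is the only allylic ring methylene because the other allylic ring position is the quaternary C1', and oxygen should be taken up at the unhindered end of the allyl radical, away from the neopentyl C6'.

Step 4
Reactants: 5 2,4,4-trimethylcyclohex-2-en-1-one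
Product: 6 (1S)-2,4,4-trimethylcyclohex-2-en-1-ol
Conditions: (R)-2-methyl-CBS-oxazaborolidine (0.2 equiv), BH3·SMe2 (0.7 equiv), THF, −20 °C; MeOH quench
Reagents that add atoms: none
Why: Corey–Bakshi–Shibata reduction: the (R)-oxazaborolidine–borane complex binds the carbonyl oxygen anti to the bulkier α-methylalkenyl flank and transfers hydride to one face only (1,2-reduction), which should give the (S) carbinol centre at C4'.

Step 5
Reactants: 7 3-methylpenta-1,4-dien-3-ol
Product: 8 5-bromo-3-methylpenta-1,3-diene (E/Z mixture)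
Conditions: PBr3 (0.4 equiv), pyridine (cat.), Et2O, −20 → 0 °C; used crude
Reagents that add atoms: phosphorus tribromide BrP(Br)Br
Why: Bromination of the tertiary bis-allylic alcohol with allylic transposition (SN2′ or ion-pair collapse at a primary terminus) gives the conjugated primary bromide; the two termini of the 3-methylpentadienyl unit are constitutionally equivalent, so only one skeleton can result.

Step 6
Reactants: 6 (1S)-2,4,4-trimethylcyclohex-2-en-1-ol; 8 5-bromo-3-methylpenta-1,3-diene
Product: 9 (1S)-2,4,4-trimethylcyclohex-2-en-1-yl 3-methylpenta-2,4-dien-1-yl ether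
Conditions: NaH (1.2 equiv), THF–DMF, 0 °C; then 8 (1.3 equiv), Bu4NI (cat.), 0 °C → rt
Reagents that add atoms: none
Why: Williamson ether synthesis: SN2 of the secondary alkoxide on the primary dienylic bromide, in which the C–O bond of the carbinol centre is not touched (retention).

Step 7
Reactants: 9 (1S)-2,4,4-trimethylcyclohex-2-en-1-yl 3-methylpenta-2,4-dien-1-yl ether
Product: 10 3-methyl-1-[(1R)-2,6,6-trimethylcyclohex-2-en-1-yl]penta-2,4-dien-1-ol
Conditions: n-BuLi (1.3 equiv), THF, −78 → −30 °C; H2O quench
Reagents that add atoms: none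
Why: [2,3]-Wittig rearrangement: lithiation at the dienylic O–CH2 (the most acidic site) and suprafacial shift across the ring allyl unit form C6'–C7' on the face that carried the C4'–O bond, so the (S) carbinol centre is relayed to (R) at C6' while the ring alkene moves to C4'=C5'; the new carbinol centre is uncontrolled and is erased in step 8.

Step 8
Reactants: 10 3-methyl-1-[(1R)-2,6,6-trimethylcyclohex-2-en-1-yl]penta-2,4-dien-1-ol
Product: 11 [(2E,4E)-3-methyl-5-[(1R)-2,6,6-trimethylcyclohex-2-en-1-yl]penta-2,4-dien-1-yl]triphenylphosphonium bromide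
Conditions: PPh3·HBr (1.05 equiv), MeOH, rt
Reagents that add atoms: triphenylphosphine hydrobromide [Br-].[PH+](c1ccccc1)(c1ccccc1)c1ccccc1
Why: Ionisation of the dienylic alcohol gives the same pentadienyl cation that the classical tertiary vinyl carbinol route to C15 Wittig salts passes through, and PPh3 captures its unhindered primary terminus (SN1 with allylic transposition), placing the double bonds at C7'=C8' and C9'=C10' (E,E under thermodynamic control) without touching C6'.

Step 9
Reactants: 11 the ε-end C15 phosphonium bromide; 12 (2E,4E,6E)-2,7-dimethylocta-2,4,6-trienedial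
Product: 13 (2E,4E,6E,8E,10E,12E)-2,7,11-trimethyl-13-[(1R)-2,6,6-trimethylcyclohex-2-en-1-yl]trideca-2,4,6,8,10,12-hexaenal
Conditions: 12 (3 equiv), NaOMe (1.1 equiv), MeOH–CH2Cl2, 0 °C → rt, dark; then heptane, 80 °C (E/Z equilibration)
Reagents that add atoms: none
Why: Wittig olefination of the semistabilised allylic ylide with an excess of the symmetrical dialdehyde should stop at the mono-adduct, and the new C11'=C12' bond, where formed cis, is a sterically hindered cis bond that reverts to E on gentle heating.

Step 10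
Reactants: 14 β-cyclocitral (2,6,6-trimethylcyclohex-1-ene-1-carbaldehyde)
Product: 15 β-cyclogeraniol [(2,6,6-trimethylcyclohex-1-en-1-yl)methanol]
Conditions: NaBH4, MeOH, 0 °C
Reagents that add atoms: none
Why: Borohydride 1,2-reduction of the enal gives the allylic alcohol needed for directed epoxidation.

Step 11
Reactants: 15 β-cyclogeraniol
Product: 16 [(1R,6R)-2,2,6-trimethyl-7-oxabicyclo[4.1.0]heptan-1-yl]methanol
Conditions: Ti(OiPr)4 (0.2 equiv), D-(−)-diethyl tartrate (0.24 equiv), t-BuOOH (2 equiv, in decane), 4 Å molecular sieves, CH2Cl2, −20 °C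
Reagents that add atoms: tert-butyl hydroperoxide CC(C)(C)OO
Why: Sharpless asymmetric epoxidation: the D-(−)-tartrate titanium complex delivers oxygen to one face of the tetrasubstituted alkene of the allylic alcohol and sets both oxirane centres; the methyl-bearing C–O carbon becomes C5 of the target (5R).

Step 12
Reactants: 16 the (1R,6R) epoxy alcohol
Product: 17 (1S,6R)-2,2,6-trimethyl-7-oxabicyclo[4.1.0]heptane-1-carbaldehyde
Conditions: (n-Pr4N)RuO4 (5 mol%), NMO (1.5 equiv), 4 Å molecular sieves, CH2Cl2, rt
Reagents that add atoms: none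
Why: Ley–Griffith oxidation under neutral conditions leaves the acid-sensitive tetrasubstituted oxirane intact, and the aldehyde has no α-hydrogen and cannot epimerise (the descriptor changes only through the priority rules).

Step 13
Reactants: 17 the (1S,6R) epoxy aldehyde
Product: 18 (1R,6R)-1-ethynyl-2,2,6-trimethyl-7-oxabicyclo[4.1.0]heptane
Conditions: dimethyl (1-diazo-2-oxopropyl)phosphonate (1.3 equiv), K2CO3 (2 equiv), MeOH, 0 °C → rt
Reagents that add atoms: dimethyl (1-diazo-2-oxopropyl)phosphonate COP(=O)(OC)C(=[N+]=[N-])C(C)=O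
Why: Seyferth–Gilbert homologation in its Ohira–Bestmann form: the diazomethylphosphonate anion adds to the aldehyde, and loss of phosphate and N2 with a 1,2-shift gives the terminal alkyne without touching the oxirane centres.

Step 14
Reactants: 19 but-2-yn-1-ol
Product: 20 (2E)-3-iodobut-2-en-1-ol
Conditions: Cp2Zr(H)Cl (2.2 equiv), THF, rt; then I2 (1.1 equiv), 0 °C
Reagents that add atoms: iodine II
Why: syn-Hydrozirconation of the alkyne (after O–Zr formation) settles zirconium on the methyl-bearing, less hindered carbon, and iodinolysis with retention gives the E vinyl iodide.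

Step 15
Reactants: 18 the ethynyl oxirane; 20 (2E)-3-iodobut-2-en-1-ol
Product: 21 (2E)-3-methyl-5-[(1R,6R)-2,2,6-trimethyl-7-oxabicyclo[4.1.0]heptan-1-yl]pent-2-en-4-yn-1-ol
Conditions: Pd(PPh3)4 (3 mol%), CuI (6 mol%), iPr2NH, THF, rt
Reagents that add atoms: none
Why: Sonogashira coupling joins C8 to C9 with retention of the E geometry of the iodide, and the mild amine base does not open the hindered oxirane.

Step 16
Reactants: 21 the epoxy enynol
Product: 22 (1R)-2-[(3E)-5-hydroxy-3-methylpenta-1,3-dien-1-ylidene]-1,3,3-trimethylcyclohexan-1-ol with the (aS) allene axis (carotenoid descriptors 5R,6S)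
Conditions: (IPr)CuCl (5 mol%), NaOtBu (10 mol%), polymethylhydrosiloxane (3 equiv Si–H), toluene, 0 °C → rt; then K2CO3, MeOH (cleavage of O–Si)
Reagents that add atoms: none
Why: Copper-hydride-catalysed SN2′ reduction of a propargyl oxirane: the NHC–copper hydride adds syn across the alkyne with copper next to the oxirane carbon and the alkoxide leaves anti to copper, so hydrogen arrives at C8 on the face opposite to the departing C6–O bond and the oxirane centre C6 is converted into the (aS) allene axis, while C5 keeps its oxygen and configuration.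

Step 17
Reactants: 22 the (1R,aS) allenediol
Product: 23 (2E)-3-[(2R,7aR)-4,4,7a-trimethyl-2,4,5,6,7,7a-hexahydro-1-benzofuran-2-yl]but-2-en-1-ol
Conditions: AgNO3 (10 mol%), CaCO3, acetone–H2O (4:1), rt, dark
Reagents that add atoms: none
Why: Silver-catalysed 5-endo cycloisomerisation of an α-hydroxyallene to a 2,5-dihydrofuran: the tertiary hydroxyl adds to C8 within the nodal plane of the C8 substituents, so the allene axis is converted into the C8 centre with H-8 cis and the side chain trans to the C5 methyl group (8R), and the neutral buffered medium avoids ionisation of the new bis-allylic ether.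

Step 18
Reactants: 23 the (2R,7aR) furanoid C15 alcohol
Product: 25 [(2E)-3-[(2R,7aR)-4,4,7a-trimethyl-2,4,5,6,7,7a-hexahydro-1-benzofuran-2-yl]but-2-en-1-yl]triphenylphosphonium bromide, via allylic bromide 24 (not isolated)
Conditions: PPh3 (1.1 equiv), CBr4 (1.1 equiv), 2,6-lutidine (0.2 equiv), CH2Cl2, −20 °C; then PPh3 (1.2 equiv), MeCN, rt
Reagents that add atoms: carbon tetrabromide BrC(Br)(Br)Br; triphenylphosphine c1ccc(cc1)P(c1ccccc1)c1ccccc1
Why: Appel bromination of the primary allylic alcohol under buffered, non-acidic conditions and quaternisation of PPh3 by the allylic bromide in the same flask (two SN2 steps at C11) avoid the protic acid that would ionise and epimerise the bis-allylic ether centre C8.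

Step 19
Reactants: 13 the C25 polyenal; 25 the furanoid C15 phosphonium bromide
Product: 26 (5R,8R,6'R)-5,8-epoxy-5,8-dihydro-β,ε-carotene (CNP0168410.1)
Conditions: NaOMe (1.2 equiv), CH2Cl2–MeOH, 0 °C → rt, argon, dark; then EtOH, 60 °C (E/Z equilibration), crystallisation
Reagents that add atoms: none
Why: Wittig olefination of the polyenal with the semistabilised ylide forms C11=C12; the 11-cis isomer formed alongside is a sterically hindered cis bond that reverts to all-E on gentle heating, and the basic, non-acidic medium preserves C5, C8 and C6'.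

Compound list
1 | 2,4-dimethylpenta-1,3-diene | CC(C)=CC(C)=C | starting material
2 | acrolein (prop-2-enal) | C=CC=O | starting material
3 | rac-2,2,4-trimethylcyclohex-3-ene-1-carbaldehyde | O=CC1CCC(C)=CC1(C)C | intermediate
4 | 1,5,5-trimethylcyclohex-1-ene | CC1=CC(C)(C)CCC1 | intermediate
5 | 2,4,4-trimethylcyclohex-2-en-1-one | CC1=CC(C)(C)CCC1=O | intermediate
6 | (1S)-2,4,4-trimethylcyclohex-2-en-1-ol | O[C@H]1CCC(C)(C)C=C1C | intermediate
7 | 3-methylpenta-1,4-dien-3-ol | C=CC(C)(O)C=C | starting material
8 | 5-bromo-3-methylpenta-1,3-diene (E/Z mixture) | C=CC(C)=CCBr | intermediate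
9 | (1S)-2,4,4-trimethylcyclohex-2-en-1-yl 3-methylpenta-2,4-dien-1-yl ether (E/Z mixture in the C5 unit) | C=CC(C)=CCO[C@H]1CCC(C)(C)C=C1C | intermediate
10 | 3-methyl-1-[(1R)-2,6,6-trimethylcyclohex-2-en-1-yl]penta-2,4-dien-1-ol (mixture at C1 and at C2=C3) | CC1=CCCC(C)(C)[C@H]1C(O)C=C(C)C=C | intermediate
11 | [(2E,4E)-3-methyl-5-[(1R)-2,6,6-trimethylcyclohex-2-en-1-yl]penta-2,4-dien-1-yl]triphenylphosphonium bromide | CC1=CCCC(C)(C)[C@H]1/C=C/C(C)=C/C[P+](c1ccccc1)(c1ccccc1)c1ccccc1.[Br-] | intermediate
12 | (2E,4E,6E)-2,7-dimethylocta-2,4,6-trienedial | O=C/C(C)=C/C=C/C=C(C)/C=O | starting material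
13 | (2E,4E,6E,8E,10E,12E)-2,7,11-trimethyl-13-[(1R)-2,6,6-trimethylcyclohex-2-en-1-yl]trideca-2,4,6,8,10,12-hexaenal | CC1=CCCC(C)(C)[C@H]1/C=C/C(C)=C/C=C/C(C)=C/C=C/C=C(C)/C=O | intermediate
14 | β-cyclocitral (2,6,6-trimethylcyclohex-1-ene-1-carbaldehyde) | CC1=C(C=O)C(C)(C)CCC1 | starting material
15 | β-cyclogeraniol [(2,6,6-trimethylcyclohex-1-en-1-yl)methanol] | CC1=C(CO)C(C)(C)CCC1 | intermediate
16 | [(1R,6R)-2,2,6-trimethyl-7-oxabicyclo[4.1.0]heptan-1-yl]methanol | OC[C@@]12O[C@]1(C)CCCC2(C)C | intermediate
17 | (1S,6R)-2,2,6-trimethyl-7-oxabicyclo[4.1.0]heptane-1-carbaldehyde | O=C[C@@]12O[C@]1(C)CCCC2(C)C | intermediate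
18 | (1R,6R)-1-ethynyl-2,2,6-trimethyl-7-oxabicyclo[4.1.0]heptane | C#C[C@@]12O[C@]1(C)CCCC2(C)C | intermediate
19 | but-2-yn-1-ol | CC#CCO | starting material
20 | (2E)-3-iodobut-2-en-1-ol | OC/C=C(\C)I | intermediate
21 | (2E)-3-methyl-5-[(1R,6R)-2,2,6-trimethyl-7-oxabicyclo[4.1.0]heptan-1-yl]pent-2-en-4-yn-1-ol | OC/C=C(\C)C#C[C@@]12O[C@]1(C)CCCC2(C)C | intermediate
22 | (1R)-2-[(3E)-5-hydroxy-3-methylpenta-1,3-dien-1-ylidene]-1,3,3-trimethylcyclohexan-1-ol, (aS) allene axis | OC/C=C(\C)C([H])=[C@]=C1C(C)(C)CCC[C@@]1(C)O | intermediate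
23 | (2E)-3-[(2R,7aR)-4,4,7a-trimethyl-2,4,5,6,7,7a-hexahydro-1-benzofuran-2-yl]but-2-en-1-ol | OC/C=C(\C)[C@H]1C=C2C(C)(C)CCC[C@@]2(C)O1 | intermediate
24 | (2R,7aR)-2-[(2E)-4-bromobut-2-en-2-yl]-4,4,7a-trimethyl-2,4,5,6,7,7a-hexahydro-1-benzofuran | BrC/C=C(\C)[C@H]1C=C2C(C)(C)CCC[C@@]2(C)O1 | intermediate (not isolated)
25 | [(2E)-3-[(2R,7aR)-4,4,7a-trimethyl-2,4,5,6,7,7a-hexahydro-1-benzofuran-2-yl]but-2-en-1-yl]triphenylphosphonium bromide | [Br-].c1ccccc1[P+](c1ccccc1)(c1ccccc1)C/C=C(\C)[C@H]1C=C2C(C)(C)CCC[C@@]2(C)O1 | intermediate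
26 | (5R,8R,6'R)-5,8-epoxy-5,8-dihydro-β,ε-carotene | CC1=CCCC(C)(C)[C@H]1/C=C/C(C)=C/C=C/C(C)=C/C=C/C=C(C)/C=C/C=C(\C)[C@H]1C=C2C(C)(C)CCC[C@@]2(C)O1 | target

Total step count: 19.
Longest linear sequence: 9 steps (steps 1, 2, 3, 4, 6, 7, 8, 9, 19; the branch through steps 10, 11, 12, 13, 15, 16, 17, 18, 19 is equally long).

Steps most likely to fail

Step 1. Cationic oligomerisation of the electron-rich, acid-sensitive diene, ene reaction, or closure of the intermediate through oxygen to a dihydropyran may outrun the carbocyclic [4+2] mode. The fallback sets out from diene 1 and makes the same two bonds in an ionic Diels–Alder reaction: 2-vinyl-1,3-dioxolane with catalytic TfOH in CH2Cl2 at −78 °C generates a dioxolanyl-stabilised allyl cation that adds stepwise across the diene and closes to 2-(2,2,4-trimethylcyclohex-3-en-1-yl)-1,3-dioxolane F1. Mild acetal hydrolysis (PPTS, wet acetone) then gives aldehyde 3, where the route is rejoined.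

Step 16. Syn leakage in the centre-to-axis transfer, hydrocupration with the opposite regiochemistry (over-reduction to a diene), or stalling of the catalyst by O-silylation may erode the allene configuration or the conversion. The fallback sets out from epoxy enynol 21 and gives up stereocontrol at C8 in exchange for robust steps. DIBAL-H (CH2Cl2, 0 °C), the aluminium-directed SN2′ reduction established for such epoxy enynols, delivers hydride syn to the oxirane oxygen and gives the allene-axis epimer (1R)-2-[(3E)-5-hydroxy-3-methylpenta-1,3-dien-1-ylidene]-1,3,3-trimethylcyclohexan-1-ol with the (aR) axis F7. Cyclisation with AgNO3 as in step 17 gives the C2 epimer (2E)-3-[(2S,7aR)-4,4,7a-trimethyl-2,4,5,6,7,7a-hexahydro-1-benzofuran-2-yl]but-2-en-1-ol F8. Acid-catalysed equilibration of the bis-allylic ether centre (trace HCl, CHCl3) and chromatographic separation of the two C2 epimers then supply alcohol 23, where the route is rejoined.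

Step 7. A competing [1,2]-shift, lithiation at the ring carbinol carbon, or addition of butyllithium to the diene may divert the rearrangement. The fallback sets out from alcohol 6 and replaces the anionic [2,3] shift by a thermal [3,3] shift with the same suprafacial sense.
- Esterification with (4-methylbenzenesulfonyl)acetic acid (DCC, DMAP, CH2Cl2) gives (1S)-2,4,4-trimethylcyclohex-2-en-1-yl (4-methylbenzenesulfonyl)acetate F2.
- Decarboxylative Ireland–Claisen rearrangement (N,O-bis(trimethylsilyl)acetamide, cat. KOAc, toluene, 110 °C) gives 1-methyl-4-({[(1R)-2,6,6-trimethylcyclohex-2-en-1-yl]methyl}sulfonyl)benzene F3.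
- Lithiation (n-BuLi, THF, −78 °C) and alkylation with ethyl (E)-4-bromo-3-methylbut-2-enoate give ethyl (2E)-3-methyl-5-(4-methylbenzenesulfonyl)-5-[(1R)-2,6,6-trimethylcyclohex-2-en-1-yl]pent-2-enoate F4.
- Base-induced elimination of sulfinate (NaOEt, EtOH) gives ethyl (2E,4E)-3-methyl-5-[(1R)-2,6,6-trimethylcyclohex-2-en-1-yl]penta-2,4-dienoate F5.
- DIBAL-H reduction gives (2E,4E)-3-methyl-5-[(1R)-2,6,6-trimethylcyclohex-2-en-1-yl]penta-2,4-dien-1-ol F6, and PPh3·HBr in MeOH converts it into salt 11, where the route is rejoined.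

Further compounds
F1 | step 1 | 2-(2,2,4-trimethylcyclohex-3-en-1-yl)-1,3-dioxolane | CC1=CC(C)(C)C(CC1)C1OCCO1
F2 | step 7 | (1S)-2,4,4-trimethylcyclohex-2-en-1-yl (4-methylbenzenesulfonyl)acetate | Cc1ccc(cc1)S(=O)(=O)CC(=O)O[C@H]1CCC(C)(C)C=C1C
F3 | step 7 | 1-methyl-4-({[(1R)-2,6,6-trimethylcyclohex-2-en-1-yl]methyl}sulfonyl)benzene | CC1=CCCC(C)(C)[C@H]1CS(=O)(=O)c1ccc(C)cc1
F4 | step 7 | ethyl (2E)-3-methyl-5-(4-methylbenzenesulfonyl)-5-[(1R)-2,6,6-trimethylcyclohex-2-en-1-yl]pent-2-enoate | CC1=CCCC(C)(C)[C@H]1C(C/C(C)=C/C(=O)OCC)S(=O)(=O)c1ccc(C)cc1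
F5 | step 7 | ethyl (2E,4E)-3-methyl-5-[(1R)-2,6,6-trimethylcyclohex-2-en-1-yl]penta-2,4-dienoate | CC1=CCCC(C)(C)[C@H]1/C=C/C(C)=C/C(=O)OCC
F6 | step 7 | (2E,4E)-3-methyl-5-[(1R)-2,6,6-trimethylcyclohex-2-en-1-yl]penta-2,4-dien-1-ol | CC1=CCCC(C)(C)[C@H]1/C=C/C(C)=C/CO
F7 | step 16 | (1R)-2-[(3E)-5-hydroxy-3-methylpenta-1,3-dien-1-ylidene]-1,3,3-trimethylcyclohexan-1-ol, (aR) allene axis | OC/C=C(\C)C([H])=[C@@]=C1C(C)(C)CCC[C@@]1(C)O
F8 | step 16 | (2E)-3-[(2S,7aR)-4,4,7a-trimethyl-2,4,5,6,7,7a-hexahydro-1-benzofuran-2-yl]but-2-en-1-ol | OC/C=C(\C)[C@@H]1C=C2C(C)(C)CCC[C@@]2(C)O1
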